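**Retrosynthetic overview**
1. The oxepine closes last. The 2'-phenoxide opens an (S)-gem-dimethyl epoxide 7-exo at its CH (inversion, giving R). That epoxide comes from an (R)-secondary mesylate next to the tertiary alcohol (inversion), so one enantioselective ketone reduction sets the only stereocentre.
2. Key C-C disconnection: C3-CH2. Both carbons are natural enolate (donor) carbons: the central carbon of a β-diketone and the methyl carbon of 3-hydroxy-3-methylbutan-2-one. The C5 ketone is used with reversed polarity as its α-bromide (enolonium equivalent). The oxidised C5 chain therefore never exists as an alkene competing with the two ring A prenyl groups.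
3. Ring C forms by cyclodehydration of the alkylated β-diketone in the same flask. The β-diketone (C2-C3 bond) comes from a crossed Claisen condensation.
4. Ring A is C-diprenylated at the very start on symmetrical phloroacetophenone, so ring C closure raises no regiochemical question.
5. Ring order: A and B are bought, then ring C, then the oxepine.

Assumption: operations run in one flask without isolation count as one step. The ee of 12 can be upgraded by recrystallising 13 if needed.

**Step 1**
Reactants: 1 2,4,6-trihydroxyacetophenone; 2 prenyl bromide (1-bromo-3-methylbut-2-ene, 2.1 equiv)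
Product: 3 1-[2,4,6-trihydroxy-3,5-bis(3-methylbut-2-en-1-yl)phenyl]ethan-1-one
Conditions: KOH (2.2 equiv), H2O/MeOH, 0 °C to rt
Reagents that add atoms: none
Why: Base-mediated electrophilic C-prenylation of the ambident acylphloroglucinol anion (the reaction used for deoxyhumulone-type hop acids) alkylates both free ring carbons, and no stereocentre is formed.

**Step 2**
Reactants: 3
Product: 4 1-[2-hydroxy-4,6-bis(methoxymethoxy)-3,5-bis(3-methylbut-2-en-1-yl)phenyl]ethan-1-one
Conditions: MOMCl (2.3 equiv), iPr2NEt (3 equiv), CH2Cl2, 0 °C to rt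
Reagents that add atoms: chloromethyl methyl ether (MOMCl), COCCl
Why: In this MOM protection (O-alkylation by a hard electrophile), the remaining ortho hydroxyl stays chelated to the acetyl carbonyl once the first is capped, so it stays free as the future ring C oxygen.

**Step 3**
Reactants: 5 methyl 2,4-dihydroxybenzoate
Product: 6 methyl 2,4-bis(methoxymethoxy)benzoate
Conditions: NaH (2.5 equiv), MOMCl (2.5 equiv), DMF, 0 °C to rt
Reagents that add atoms: chloromethyl methyl ether (MOMCl), COCCl
Why: MOM protection through the sodium phenoxides, with NaH needed because the 2-OH is chelated to the ester.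

**Step 4**
Reactants: 4; 6 (1.2 equiv)
Product: 7 1-[2,4-bis(methoxymethoxy)phenyl]-3-[2-hydroxy-4,6-bis(methoxymethoxy)-3,5-bis(3-methylbut-2-en-1-yl)phenyl]propane-1,3-dione (keto/enol mixture)
Conditions: LiN(SiMe3)2 (3.3 equiv), THF, -78 °C to 45 °C; cold 1 M HCl quench
Reagents that add atoms: none
Why: Crossed Claisen condensation of the dilithiated ketone (phenoxide plus enolate) with a non-enolisable ester, driven by deprotonation of the β-diketone formed.

**Step 5**
Reactants: 8 3-hydroxy-3-methylbutan-2-one
Product: 9 1-bromo-3-hydroxy-3-methylbutan-2-one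
Conditions: Br2 (1.0 equiv), MeOH, 0-5 °C; then H2O
Reagents that add atoms: bromine, BrBr
Why: Acid-catalysed α-bromination of a ketone that can enolise only toward its methyl group turns that donor carbon into an acceptor (enolonium equivalent).

**Step 6 (key step)**
Reactants: 7; 9 (1.1 equiv)
Product: 11 2-[2,4-bis(methoxymethoxy)phenyl]-3-(3-hydroxy-3-methyl-2-oxobutyl)-5,7-bis(methoxymethoxy)-6,8-bis(3-methylbut-2-en-1-yl)-4H-chromen-4-one, via triketone 10 (not isolated)
Conditions: K2CO3 (1.05 equiv), acetone, 0 °C to rt; filter, concentrate; PPTS (0.2 equiv), toluene, 4 Å sieves, 60 °C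
Reagents that add atoms: none
Why: SN2 C-alkylation of the soft potassium β-diketonate by the α-bromoketone (umpolung, a2 synthon) joins two carbons that are both natural enolate donors and creates the dissonant 1,4-dioxygen pattern; one equivalent of mild base keeps the chelated phenol protonated; mild acid then ionises the cyclic hemiketal (stabilised by electron-rich ring B) and closes ring C (flavone cyclodehydration) while the aryl MOM ethers survive; C3 becomes sp2, so no stereocentre remains.

**Step 7**
Reactants: 11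
Product: 12 2-[2,4-bis(methoxymethoxy)phenyl]-3-[(2R)-2,3-dihydroxy-3-methylbutyl]-5,7-bis(methoxymethoxy)-6,8-bis(3-methylbut-2-en-1-yl)-4H-chromen-4-one
Conditions: (S)-2-methyl-CBS-oxazaborolidine [(S)-1-methyl-3,3-diphenyltetrahydro-1H,3H-pyrrolo[1,2-c][1,3,2]oxazaborole, 0.3 equiv], catecholborane (3 equiv), toluene/CH2Cl2, -78 to -40 °C; MeOH, then 1 M NaOH wash
Reagents that add atoms: none
Why: Corey-Bakshi-Shibata reduction in which the O-borylated CMe2O group is the large substituent and CH2 the small one, so the (S)-catalyst gives the R carbinol (as for tert-alkyl ketones); catecholborane leaves the prenyl alkenes alone at low temperature, and the chromone carbonyl (vinylogous ester) is inert.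

**Step 8**
Reactants: 12
Product: 13 (2R)-1-{2-[2,4-bis(methoxymethoxy)phenyl]-5,7-bis(methoxymethoxy)-6,8-bis(3-methylbut-2-en-1-yl)-4-oxo-4H-chromen-3-yl}-3-hydroxy-3-methylbutan-2-yl methanesulfonate
Conditions: MsCl (1.2 equiv), Et3N (2 equiv), CH2Cl2, -20 to 0 °C
Reagents that add atoms: methanesulfonyl chloride, CS(=O)(=O)Cl
Why: Chemoselective O-sulfonylation (mesylation) of the secondary alcohol, with the tertiary one inert and the C-O bond untouched, so R is retained.

**Step 9**
Reactants: 13
Product: 16 target CNP0328977.2 (R), via tetraphenol mesylate 14 (not isolated), via phenol epoxide 15 (not isolated)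
Conditions: 2 M HCl in MeOH, 35-40 °C; cool to 0 °C, K2CO3 (neutralisation plus 6 equiv), Ar, 45 °C; acidify to pH 5
Reagents that add atoms: none
Why: Acetal methanolysis removes the four MOM groups; base then triggers a 3-exo-tet Williamson epoxide closure by the tertiary alkoxide (inversion, S-epoxide), and a 7-exo-tet opening at the less substituted epoxide carbon by the 2'-phenoxide (second inversion, R), the base-mode closure known for 2-(2-hydroxypropan-2-yl)benzoxepanes; no other phenoxide can reach the epoxide intramolecularly.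

**Compound list**
1 | 2,4,6-trihydroxyacetophenone | CC(=O)c1c(O)cc(O)cc1O | starting material
2 | prenyl bromide | CC(C)=CCBr | starting material
3 | 3,5-diprenylphloroacetophenone | CC(=O)c1c(O)c(CC=C(C)C)c(O)c(CC=C(C)C)c1O | intermediate
4 | 2-hydroxy-4,6-bis(MOM-oxy)-3,5-diprenylacetophenone | CC(=O)c1c(O)c(CC=C(C)C)c(OCOC)c(CC=C(C)C)c1OCOC | intermediate
5 | methyl 2,4-dihydroxybenzoate | COC(=O)c1ccc(O)cc1O | starting material
6 | methyl 2,4-bis(methoxymethoxy)benzoate | COCOc1ccc(C(=O)OC)c(OCOC)c1 | intermediate
7 | β-diketone | COCOc1ccc(C(=O)CC(=O)c2c(O)c(CC=C(C)C)c(OCOC)c(CC=C(C)C)c2OCOC)c(OCOC)c1 | intermediate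
8 | 3-hydroxy-3-methylbutan-2-one | CC(=O)C(C)(C)O | starting material
9 | 1-bromo-3-hydroxy-3-methylbutan-2-one | O=C(CBr)C(C)(C)O | intermediate
10 | 2-(3-hydroxy-3-methyl-2-oxobutyl) β-diketone (triketone, racemic, epimerisable) | COCOc1ccc(C(=O)C(CC(=O)C(C)(C)O)C(=O)c2c(O)c(CC=C(C)C)c(OCOC)c(CC=C(C)C)c2OCOC)c(OCOC)c1 | intermediate
11 | flavone ketone | CC(C)=CCc1c(OCOC)c(CC=C(C)C)c2oc(-c3ccc(OCOC)cc3OCOC)c(CC(=O)C(C)(C)O)c(=O)c2c1OCOC | intermediate
12 | (R)-diol | CC(C)=CCc1c(OCOC)c(CC=C(C)C)c2oc(-c3ccc(OCOC)cc3OCOC)c(C[C@@H](O)C(C)(C)O)c(=O)c2c1OCOC | intermediate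
13 | (R)-secondary mesylate | CC(C)=CCc1c(OCOC)c(CC=C(C)C)c2oc(-c3ccc(OCOC)cc3OCOC)c(C[C@@H](OS(C)(=O)=O)C(C)(C)O)c(=O)c2c1OCOC | intermediate
14 | tetraphenol (R)-mesylate | CC(C)=CCc1c(O)c(CC=C(C)C)c2oc(-c3ccc(O)cc3O)c(C[C@@H](OS(C)(=O)=O)C(C)(C)O)c(=O)c2c1O | intermediate
15 | tetraphenol (S)-epoxide | CC(C)=CCc1c(O)c(CC=C(C)C)c2oc(-c3ccc(O)cc3O)c(C[C@@H]4OC4(C)C)c(=O)c2c1O | intermediate
16 | CNP0328977.2, (R) | CC(C)=CCc1c(O)c(CC=C(C)C)c2oc3c(c(=O)c2c1O)C[C@H](C(C)(C)O)Oc1cc(O)ccc1-3 | target

**Step count**
Total steps: 9. Longest linear sequence: 7 (steps 1, 2, 4, 6, 7, 8, 9).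

**Steps most likely to fail**

Step 6. The bromoketone may O-alkylate the chelated phenol or the enolate oxygen. The triketone may also drift to furans (Feist-Benary or Paal-Knorr type). The fallback makes the same C3-CH2 bond without base, one oxidation level higher. It sets out from 7 and 8. SeO2 in aqueous dioxane at 60 °C oxidises 8 to 3-hydroxy-3-methyl-2-oxobutanal F1. F1 condenses with 7 under L-proline catalysis to the alkylidene triketone F2. Hantzsch ester (diethyl 2,6-dimethyl-1,4-dihydropyridine-3,5-dicarboxylate) reduces F2 in the same flask. The fallback comes back to the route at 10, which is closed to 11 with PPTS as before.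

Step 7. The two flanks of the ketone are both bulky, and the boryloxy group may lower the ee. The fallback replaces catalyst control by resolution with recycling. It sets out from 11. NaBH4 in MeOH at 0 °C gives the racemic diol, that is 12 together with the (S)-diol F3. DCC/DMAP esterification with (S)-2-methoxy-2-phenylacetic acid gives the (R)-carbinyl ester F4 and the (S)-carbinyl ester F5, which are separated on silica. K2CO3/MeOH on F4 comes back to the route at 12. F5 is hydrolysed to F3 and oxidised with Dess-Martin periodinane back to 11.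

Step 9. The mesylate has to survive the acid stage: the chromone carbonyl could participate, and free ortho-prenylphenols can cyclise to chromans. The 7-exo closure must also beat intermolecular opening. The fallback keeps acid and leaving group apart. It sets out from 12. HCl/MeOH first gives the tetraphenol (R)-diol F6. Excess MsCl/Et3N/DMAP gives the pentamesylate F7, whose aryl mesylates serve as base-labile masks. NaOH in MeOH/THF/H2O cleaves the aryl mesylates and closes the epoxide. The fallback comes back to the route at 15, which cyclises in the same flask to 16.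

**Further compounds**
F1 | step 6 | 3-hydroxy-3-methyl-2-oxobutanal | CC(C)(O)C(=O)C=O
F2 | step 6 | alkylidene triketone (Knoevenagel adduct of 7 and F1) | COCOc1ccc(C(=O)C(=CC(=O)C(C)(C)O)C(=O)c2c(O)c(CC=C(C)C)c(OCOC)c(CC=C(C)C)c2OCOC)c(OCOC)c1
F3 | step 7 | (S)-diol, enantiomer of 12 | CC(C)=CCc1c(OCOC)c(CC=C(C)C)c2oc(-c3ccc(OCOC)cc3OCOC)c(C[C@H](O)C(C)(C)O)c(=O)c2c1OCOC
F4 | step 7 | (S)-2-methoxy-2-phenylacetate of 12 | CC(C)=CCc1c(OCOC)c(CC=C(C)C)c2oc(-c3ccc(OCOC)cc3OCOC)c(C[C@@H](OC(=O)[C@@H](OC)c3ccccc3)C(C)(C)O)c(=O)c2c1OCOC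
F5 | step 7 | (S)-2-methoxy-2-phenylacetate of F3 | CC(C)=CCc1c(OCOC)c(CC=C(C)C)c2oc(-c3ccc(OCOC)cc3OCOC)c(C[C@H](OC(=O)[C@@H](OC)c3ccccc3)C(C)(C)O)c(=O)c2c1OCOC
F6 | step 9 | tetraphenol (R)-diol | CC(C)=CCc1c(O)c(CC=C(C)C)c2oc(-c3ccc(O)cc3O)c(C[C@@H](O)C(C)(C)O)c(=O)c2c1O
F7 | step 9 | pentamesylate of F6 (four aryl, one secondary alkyl) | CC(C)=CCc1c(OS(C)(=O)=O)c(CC=C(C)C)c2oc(-c3ccc(OS(C)(=O)=O)cc3OS(C)(=O)=O)c(C[C@@H](OS(C)(=O)=O)C(C)(C)O)c(=O)c2c1OS(C)(=O)=O
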